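**Retrosynthetic overview**
- The target is the 7‑O‑acetate of itself minus the ester. The only ring to be built, the 2,2‑dimethyl‑2H‑pyran fused to ring B at O4'/C5', comes last, from the 4'‑phenol and 3‑methylbut‑2‑enal.
- This leads back to (S)‑7,4'‑dihydroxy‑8,3'‑diprenylflavanone. Both C‑prenyl bonds (C8–CH2 and C3'–CH2) are cut at once by a twofold aromatic Claisen rearrangement of the 7,4'‑bis(1,1‑dimethylallyl) ether.
- Feature used: each phenolic oxygen of the flavanone (O7 on ring A, O4' on ring B) sits on the carbon next to the one that must carry a prenyl group (C8 next to C7, C3' next to C4'). An O→C [3,3] transfer therefore reaches both sites from the two OH groups already present.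
- The bis ether comes from (S)‑liquiritigenin (rings A, C and B and the C2 stereocentre are bought) and the methyl carbonate of 2‑methylbut‑3‑en‑2‑ol.

Key step: step 3

Flavanone numbering is used throughout (O1, C2, C3, C4=O, ring A C5–C8, ring B C1'–C6'); prenyl = 3‑methylbut‑2‑en‑1‑yl.
Assumption: commercial (S)‑liquiritigenin is taken as enantiomerically pure at C2; because 4'‑hydroxyflavanones racemise under base, this is verified by chiral HPLC before use and no strong base is used anywhere in the route.
Assumption: in the key step the ring‑B ether is taken to rearrange before the ring‑A ether; the opposite order leads to the same product.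

**Step 1**
Reactants: 1 2‑methylbut‑3‑en‑2‑ol; 2 methyl chloroformate
Product: 3 methyl 2‑methylbut‑3‑en‑2‑yl carbonate
Conditions: n‑BuLi (1.05 equiv), THF, −78 °C; then 2, −78 → 0 °C
Reagents that add atoms: methyl chloroformate, COC(=O)Cl
Why: Alkoxycarbonylation of the lithium alkoxide of the tertiary allylic alcohol with a chloroformate is the standard way to make such a carbonate, which forms only sluggishly from the free alcohol and an amine base.

**Step 2**
Reactants: 4 (S)‑liquiritigenin [(2S)‑7,4'‑dihydroxyflavanone]; 3 methyl 2‑methylbut‑3‑en‑2‑yl carbonate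
Product: 5 (S)‑7,4'‑bis(2‑methylbut‑3‑en‑2‑yloxy)flavanone
Conditions: 3 (3 equiv), Pd(PPh3)4 (5 mol%), THF, 0–4 °C, Ar; stopped at full bis‑etherification; chromatography on Et3N‑deactivated silica
Reagents that add atoms: methyl 2‑methylbut‑3‑en‑2‑yl carbonate, COC(=O)OC(C)(C)C=C
Why: In this decarboxylative Tsuji–Trost O‑allylation, Pd(0) ionises 3 to a 1,1‑dimethyl‑π‑allyl complex and methoxide (after loss of CO2), the phenol quenches the methoxide at once, and at low temperature the phenoxide attacks the more substituted allyl terminus under kinetic control to give the tertiary ether without external base that could open the flavanone at C2.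

**Step 3**
Reactants: 5 (S)‑7,4'‑bis(2‑methylbut‑3‑en‑2‑yloxy)flavanone
Product: 9 (S)‑7,4'‑dihydroxy‑8,3'‑diprenylflavanone, via ring‑B dienone 6 (not isolated), via mono‑rearranged phenol 7 (not isolated), via ring‑A dienone 8 (not isolated)
Conditions: o‑xylene (degassed, dilute), 125 °C, Ar, base‑washed glassware, dark; chromatography to remove the C6 isomer
Reagents that add atoms: none
Why: Each aryl 1,1‑dimethylallyl ether undergoes a concerted suprafacial [3,3] shift through a chair‑like six‑membered transition state in which the O–CMe2 bond breaks as the vinyl CH2 bonds to the ortho ring carbon, giving 6‑prenylcyclohexa‑2,4‑dienones (6, then 8) that enolise to the phenols; this is the aromatic Claisen rearrangement of tert‑prenyl aryl ethers, which the gem‑dimethyl group (crowded tertiary ether lost, trisubstituted alkene gained) allows near 125 °C. No ring is closed and no lasting stereocentre is created, since the sp3 ring carbons of the dienones are erased on tautomerisation. On ring B the two ortho carbons C3' and C5' are equivalent, so no regiochemical question arises there. On ring A the shift must go to C8 and not C6, and this is favoured because the push–pull unit O1–C8a=C4a–C4=O localises the C8a=C4a double bond and so leaves C7–C8 (not C6–C7) with the higher double‑bond character, the same bond fixation that sends related 7‑allyloxy chromanones and coumarins and 4‑allyloxy‑2‑hydroxyaryl ketones to the carbon between the two oxygens; the C6 isomer is expected as the minor product. Neutral aprotic conditions protect the C2 stereocentre (no base for retro‑oxa‑Michael opening, no acid to ionise the tertiary ether to isoprene), and 125 °C lies below the range in which ortho‑prenylphenols cyclise to chromans or dihydrobenzofurans.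

**Step 4**
Reactants: 9 (S)‑7,4'‑dihydroxy‑8,3'‑diprenylflavanone; 10 acetic anhydride
Product: 11 (S)‑7‑acetoxy‑4'‑hydroxy‑8,3'‑diprenylflavanone
Conditions: Ac2O (1.0 equiv), Et3N (1.05 equiv), CH2Cl2, −20 → 0 °C
Reagents that add atoms: acetic anhydride, CC(=O)OC(C)=O
Why: The 7‑OH is para to the C4 carbonyl (a vinylogous carboxylic acid, clearly more acidic than the 4'‑OH), so one equivalent of a weak amine base ionises it selectively and this phenoxide is O‑acylated (phenol acetylation), while the 7‑phenoxide itself disfavours ring opening at C2.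

**Step 5**
Reactants: 11 (S)‑7‑acetoxy‑4'‑hydroxy‑8,3'‑diprenylflavanone; 12 3‑methylbut‑2‑enal
Product: 15 (2S)‑7‑acetoxy‑2‑[2,2‑dimethyl‑8‑prenyl‑2H‑chromen‑6‑yl]‑8‑prenylchroman‑4‑one, via benzodioxaborin 13 (not isolated), via ortho‑quinone methide 14 (not isolated)
Conditions: 12 (2 equiv), PhB(OH)2 (1.1 equiv), AcOH, PhMe, reflux with azeotropic removal of water
Reagents that add atoms: 3‑methylbut‑2‑enal, CC(C)=CC=O
Why: In this phenylboronic acid‑mediated chromenylation of a phenol with an enal, the aryl boronate delivers the aldehyde to the only free ortho carbon of ring B (C5') to give 13, which loses PhBO on heating to the ortho‑quinone methide 14 that closes by oxa‑6π electrocyclisation to the 2,2‑dimethyl‑2H‑chromene; the 7‑acetate blocks the same process at O7/C6, and acetic acid as additive makes any acyl exchange degenerate.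

**Step 6**
Reactants: 15 (2S)‑7‑acetoxy‑2‑[2,2‑dimethyl‑8‑prenyl‑2H‑chromen‑6‑yl]‑8‑prenylchroman‑4‑one
Product: 16 (2S)‑7‑hydroxy‑2‑[2,2‑dimethyl‑8‑prenyl‑2H‑chromen‑6‑yl]‑8‑prenylchroman‑4‑one (target)
Conditions: NH4OAc (excess), MeOH/H2O 4:1, rt
Reagents that add atoms: none
Why: The acetate of the acidic 7‑phenol is an activated aryl ester that should undergo near‑neutral ammonium acetate‑mediated methanolysis (transesterification), conditions that leave the chromene, the prenyl groups and the C2 centre alone (the 4'‑oxygen is now alkylated, so the quinone‑methide route to racemisation is closed).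

**Compound list**
1 | 2‑methylbut‑3‑en‑2‑ol | CC(C)(O)C=C | starting material
2 | methyl chloroformate | COC(=O)Cl | starting material
3 | methyl 2‑methylbut‑3‑en‑2‑yl carbonate | COC(=O)OC(C)(C)C=C | intermediate
4 | (S)‑liquiritigenin, (2S)‑7,4'‑dihydroxyflavanone | O=C1C[C@@H](c3ccc(O)cc3)Oc2cc(O)ccc21 | starting material
5 | (S)‑7,4'‑bis(2‑methylbut‑3‑en‑2‑yloxy)flavanone | O=C1C[C@@H](c3ccc(OC(C)(C)C=C)cc3)Oc2cc(OC(C)(C)C=C)ccc21 | intermediate
6 | ring‑B dienone: C3' is sp3 (H, prenyl), C4'=O, 7‑ether intact; epimers at C3' | O=C1C[C@@H](C3=CC(CC=C(C)C)C(=O)C=C3)Oc2cc(OC(C)(C)C=C)ccc21 | intermediate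
7 | (S)‑4'‑hydroxy‑3'‑prenyl‑7‑(2‑methylbut‑3‑en‑2‑yloxy)flavanone | O=C1C[C@@H](c3ccc(O)c(CC=C(C)C)c3)Oc2cc(OC(C)(C)C=C)ccc21 | intermediate
8 | ring‑A dienone: C8 is sp3 (H, prenyl), C7=O, C8a=C4a and C5=C6 double bonds; epimers at C8 | O=C1C[C@@H](c3ccc(O)c(CC=C(C)C)c3)OC2=C1C=CC(=O)C2CC=C(C)C | intermediate
9 | (S)‑7,4'‑dihydroxy‑8,3'‑diprenylflavanone | O=C1C[C@@H](c3ccc(O)c(CC=C(C)C)c3)Oc2c(CC=C(C)C)c(O)ccc21 | intermediate
10 | acetic anhydride | CC(=O)OC(C)=O | starting material
11 | (S)‑7‑acetoxy‑4'‑hydroxy‑8,3'‑diprenylflavanone | O=C1C[C@@H](c3ccc(O)c(CC=C(C)C)c3)Oc2c(CC=C(C)C)c(OC(C)=O)ccc21 | intermediate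
12 | 3‑methylbut‑2‑enal | CC(C)=CC=O | starting material
13 | 2‑phenyl‑4‑(2‑methylprop‑1‑enyl)‑4H‑1,3,2‑benzodioxaborin spanning O4'/C5' of ring B of 11; epimers at the new CH | O=C1C[C@@H](c3cc(CC=C(C)C)c4OB(c5ccccc5)OC(C=C(C)C)c4c3)Oc2c(CC=C(C)C)c(OC(C)=O)ccc21 | intermediate
14 | ortho‑quinone methide of ring B: C4'=O, C5'=CH–CH=CMe2 | O=C1C[C@@H](C3=CC(=CC=C(C)C)C(=O)C(CC=C(C)C)=C3)Oc2c(CC=C(C)C)c(OC(C)=O)ccc21 | intermediate
15 | (2S)‑7‑acetoxy‑2‑[2,2‑dimethyl‑8‑prenyl‑2H‑chromen‑6‑yl]‑8‑prenylchroman‑4‑one | O=C1C[C@@H](c3cc(CC=C(C)C)c4OC(C)(C)C=Cc4c3)Oc2c(CC=C(C)C)c(OC(C)=O)ccc21 | intermediate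
16 | (2S)‑7‑hydroxy‑2‑[2,2‑dimethyl‑8‑prenyl‑2H‑chromen‑6‑yl]‑8‑prenylchroman‑4‑one | CC(C)=CCc1cc([C@@H]2CC(=O)c3ccc(O)c(CC=C(C)C)c3O2)cc2c1OC(C)(C)C=C2 | target

**Step count**
Total: 6 steps. Longest linear sequence: 6 steps (1 → 3 → 5 → 9 → 11 → 15 → 16), or 5 from (S)‑liquiritigenin 4. The configuration at C2 is to be checked by chiral HPLC after steps 2, 3, 4 and 5.

**Steps most likely to fail**

Step 3 (key step). On the slower ring‑A ether, heterolysis of the O–CMe2 bond (loss of isoprene, possibly promoted by the acidic 7‑phenol as it forms) and migration to C6 may compete with the shift to C8, and long heating may erode C2. Fallback, which keeps a double O→C [3,3] transfer but separates C–C bond formation from installation of the gem‑dimethyl termini: starting from 4, Pd‑catalysed bis‑O‑allylation with allyl methyl carbonate (Pd(PPh3)4, THF, rt) should give (S)‑7,4'‑bis(allyloxy)flavanone F1, whose primary allyl ethers cannot fragment to a diene. Thermal double Claisen rearrangement in degassed o‑dichlorobenzene at about 190 °C should give (S)‑8,3'‑diallyl‑7,4'‑dihydroxyflavanone F2. Twofold olefin cross‑metathesis with excess 2‑methylbut‑2‑ene (second‑generation Ru benzylidene catalyst, CH2Cl2, 40 °C) should then convert both allyl groups into prenyl groups, rejoining the route at 9. The higher Claisen temperature makes the C2 check mandatory at F2.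

Step 5. Ortho‑hydroxyalkylation of the unactivated, mono‑phenolic ring B by the enal may be slow, so that acid‑induced cyclisation of the 3'‑prenyl group onto O4' or slow loss of C2 integrity at reflux takes over. Fallback by the propargyl ether route: starting from 11, O‑alkylation with 3‑chloro‑3‑methylbut‑1‑yne (K2CO3, KI, CuI cat., dry acetone, 40 °C; the aryl acetate tolerates anhydrous carbonate) should give (S)‑7‑acetoxy‑4'‑(2‑methylbut‑3‑yn‑2‑yloxy)‑8,3'‑diprenylflavanone F3. Heating in o‑xylene at 130–140 °C should effect propargyl Claisen rearrangement to C5' (the only free ortho carbon), 1,5‑H shift and oxa‑6π electrocyclisation, rejoining the route at 15.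

Step 2. Pd(0) may re‑ionise the first‑formed tertiary ether of the acidic 7‑phenol and isomerise it to the linear prenyl ether, or the second etherification may stall. Fallback by the classical two‑stage route: starting from 4, Cu‑catalysed O‑alkylation of both phenols with 3‑chloro‑3‑methylbut‑1‑yne (CuCl2·2H2O cat., DBU, MeCN, 0 °C, short reaction time to limit base exposure of C2) should give (S)‑7,4'‑bis(2‑methylbut‑3‑yn‑2‑yloxy)flavanone F4. Semi‑hydrogenation of both alkynes (H2, Pb‑poisoned Pd/CaCO3, quinoline, EtOAc, rt) should then give the bis(1,1‑dimethylallyl) ether, rejoining the route at 5.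

**Further compounds**
F1 | step 3 | (S)‑7,4'‑bis(allyloxy)flavanone | O=C1C[C@@H](c3ccc(OCC=C)cc3)Oc2cc(OCC=C)ccc21
F2 | step 3 | (S)‑8,3'‑diallyl‑7,4'‑dihydroxyflavanone | O=C1C[C@@H](c3ccc(O)c(CC=C)c3)Oc2c(CC=C)c(O)ccc21
F3 | step 5 | (S)‑7‑acetoxy‑4'‑(2‑methylbut‑3‑yn‑2‑yloxy)‑8,3'‑diprenylflavanone | O=C1C[C@@H](c3ccc(OC(C)(C)C#C)c(CC=C(C)C)c3)Oc2c(CC=C(C)C)c(OC(C)=O)ccc21
F4 | step 2 | (S)‑7,4'‑bis(2‑methylbut‑3‑yn‑2‑yloxy)flavanone | O=C1C[C@@H](c3ccc(OC(C)(C)C#C)cc3)Oc2cc(OC(C)(C)C#C)ccc21
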